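(All runs come from a simulation from invented constants; scatter was added.)

Amounts first: the oak flask starts at [starting material] = 0.48 M and [protic impurity] = 0.036 M, and at 6.00 min it holds 30.1 % of target with 0.8 % of starting material still free.

all flasks: starting material 0.48 M
- oak: protic impurity 0.036 M; temperature 120 °C; run made earlier
- green: protic impurity 0.0240 M; temperature 120 °C; time 30 min
- violet: protic impurity 0.0240 M; temperature 140 °C; time 30 min
- teal: protic impurity 0.0240 M; temperature 100 °C; time 30 min

oak run (percent of the starting material charged)

| time / min | target / % | starting material / % |
|---|---|---|
| 0.500 | 10.0 | 59.4 |
| 1.00 | 16.8 | 38.3 |
| 2.50 | 26.3 | 12.9 |
| 6.00 | 30.1 | 0.8 |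

(readings scatter by 0.3 percentage points)

- the numbers in the tables scatter by 0.3 percentage points (one standard deviation)
- the earlier runs do not show what temperature does; that part of a forecast is a guess
- a reading or a percentage of target counts all its forms, free or not
- no earlier run changes the charge of protic impurity; that part of a forecast is a guess
- a reading of starting material is of its free form alone

1. the best flask by amount of target, in percent of the starting material charged; "all alike" if 1.5 percentage points covers them all (green / violet / teal / all alike)
2. amount of target at the end, in percent of the starting material charged, green
3. amount of target at the end, in percent of the starting material charged, violet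
4. amount of target at the end, in percent of the starting material charged, teal

Target per starting material gone is 30.3 % at that reading, so my first estimate is that figure for each new flask. I object to it myself, though: at the first oak reading the same ratio is 24.6 %, and each reading scatters by just 0.3 percentage points. Some starting material seems to go without giving target. The protic impurity amounts to 7.50 % of the starting material, so I suppose that it takes starting material one for one and subtract that first. The ratio then reads 30.2 % at the first reading and 32.8 % at the last. The gap shrinks but stays, so I keep the last reading, the nearest to the end asked about.

This gives my quantity, the working share: target per starting material gone by routes other than the impurity, a selectivity, 0.328. End target is the working share times the charge minus the impurity's share of it, so green should give 31.2 %.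

But no earlier run changes the impurity, so one for one is a supposition. Without that loss green gives 30.3 %, and the two estimates differ by 0.90 points, under the margin of 1.5 points, so the doubt costs little. Time is the next objection. The oak readings fall at about 0.783 /min, and a first-order fall with a rate 5.10 times lower still drops by a factor of 100 in 30 min, but how far the rate in teal lies below the one in oak is a guess. Temperature remains: oak cannot say how it moves the working share, so for violet and teal my 31.2 % is a guess.

The forecast says 31.2 % for green (29.5 % to 33 %), 30.5 % for violet (23 % to 37 %) and 31.3 % for teal (25 % to 37 %), hence all alike. Its ground is that the remainder “gives target at about 0.33 per unit consumed”. For green its number is mine, and for violet and teal it departs slightly from mine.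

The flasks give 31.4 % in green, 30.9 % in violet and 30.6 % in teal, a spread of 0.80 points, so the answer is all alike.

    starting material → target (k = 0.0454 /min, Ea = 109 kJ/mol)
    starting material → side product A (k = 0.0271 /min, Ea = 125 kJ/mol)
    starting material → side product B (k = 0.0658 /min, Ea = 100 kJ/mol)
    starting material + protic impurity → quenched substrate (k = 13.2 /M/min, Ea = 78.0 kJ/mol)
    crystals ⇌ target, rate k5*(cs5 - [target]) while solid is left; crystals form when [target] > cs5 (solubility = 13.0 mM, k = 0.351 /min)
    starting material + target ⇌ idle adduct, settled at all times (K = 1.40 /M, ΔH = −3.00 kJ/mol)
    (constants at 100 °C)

The further flask is green with 0.096 M of protic impurity, 0.200 equiv to the starting material. The same reckoning subtracts 20.0 % of the charge and, with the working share 0.328, gives 26.3 % of target. The flask gives 26.4 % at 30.0 min. Its quenched substrate stands at 20.0 %, against 5.00 % in green, and its protic impurity at 0 % of its own charge.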